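**Retrosynthetic overview**
- The last step only removes an ester. Before it, one operation closes ring C through the O1–C8a bond and then joins C4 to ring D, using the acylphloroglucinol as a carbon nucleophile.
- Enabling feature: in ring A the C7 hydroxyl is para to C4a. Ionising C4 therefore gives a para-quinone methide in which C8a is the β-carbon of the C7 dienone, six atoms from the C2 oxygen (O1–C2–C3–C4–C4a–C8a). A fluorine on C8a makes this carbon a vinylogous acyl fluoride.
- The precursor is an open-chain (1S,3S)-1,3-diarylpropane-1,3-diol. Asymmetric transfer hydrogenation of a 1,3-diketone sets C2; the second carbinol is sacrificed in the key step.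
- The diketone comes from C-acylation of silylated 2-fluoro-4-hydroxyacetophenone with 4-(pivaloyloxy)benzoyl chloride. Ring D comes from phloroglucinol and dodecanoyl chloride.
- Rings A, B and D are bought as benzene rings. Ring C is the only ring formed, in step 7.

Key step: step 7

Remark: the SMILES is read as the (2S,4R), 2,4-trans flavan. Chroman numbering is used throughout (O1, C2, C3, C4, C4a, C5 to C8, C8a; ring A benzo ring, ring B the C2 aryl group, ring C the pyran, ring D the acylphloroglucinol).

**Step 1**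
Reactants: 1 1-(2-fluoro-4-hydroxyphenyl)ethan-1-one
Product: 2 1-{4-[(tert-butyldimethylsilyl)oxy]-2-fluorophenyl}ethan-1-one
Conditions: TBSCl (1.1 equiv), imidazole (2 equiv), DMF, rt
Reagents that add atoms: tert-butyl(chloro)dimethylsilane, CC(C)(C)[Si](C)(C)Cl
Why: Imidazole-promoted silyl ether formation masks the acidic phenol so that the methyl ketone can be enolised and C-acylated in step 3.

**Step 2**
Reactants: 3 4-hydroxybenzoic acid
Product: 4 4-(pivaloyloxy)benzoic acid
Conditions: PivCl (1.1 equiv), NaOH (2.2 equiv), H2O/THF, 0 °C; then aq. HCl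
Reagents that add atoms: pivaloyl chloride, CC(C)(C)C(Cl)=O
Why: Schotten–Baumann O-acylation of the phenoxide gives the aryl pivalate, an electron-poor mask for the ring B oxygen that later keeps C2 from ionising.

**Step 3**
Reactants: 2 1-{4-[(tert-butyldimethylsilyl)oxy]-2-fluorophenyl}ethan-1-one; 4 4-(pivaloyloxy)benzoic acid
Product: 6 4-(3-{4-[(tert-butyldimethylsilyl)oxy]-2-fluorophenyl}-3-oxopropanoyl)phenyl pivalate, via 4-(pivaloyloxy)benzoyl chloride 5 (not isolated)
Conditions: 4, (COCl)2, DMF (cat.), CH2Cl2, 0 °C to rt, evaporate; then 2, MgBr2·OEt2 (2.5 equiv), i-Pr2NEt (3 equiv), CH2Cl2, rt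
Reagents that add atoms: none
Why: Crossed Claisen-type C-acylation by soft enolisation, in which the magnesium enolate of ketone 2 is acylated on carbon by acid chloride 5 and the chelated magnesium diketonate resists a second acylation.

**Step 4**
Reactants: 6 4-(3-{4-[(tert-butyldimethylsilyl)oxy]-2-fluorophenyl}-3-oxopropanoyl)phenyl pivalate
Product: 7 4-[(1S,3S)-3-{4-[(tert-butyldimethylsilyl)oxy]-2-fluorophenyl}-1,3-dihydroxypropyl]phenyl pivalate
Conditions: RuCl[(S,S)-TsDPEN](p-cymene) (2 mol %), HCO2H/Et3N (5:2), CH2Cl2, 35 °C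
Reagents that add atoms: none
Why: Noyori–Ikariya asymmetric transfer hydrogenation of both aryl ketones under catalyst control, in which the (S,S)-TsDPEN ligand directs hydride to the same face of each aryl ketone and so sets the carbinol next to ring B, the future C2, as S, while the second carbinol is erased in step 7.

**Step 5**
Reactants: 7 4-[(1S,3S)-3-{4-[(tert-butyldimethylsilyl)oxy]-2-fluorophenyl}-1,3-dihydroxypropyl]phenyl pivalate
Product: 8 4-[(1S,3S)-3-(2-fluoro-4-hydroxyphenyl)-1,3-dihydroxypropyl]phenyl pivalate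
Conditions: Bu4NF (1.1 equiv), AcOH (1.2 equiv), THF, 0 °C
Reagents that add atoms: none
Why: Fluoride-induced cleavage of the aryl silyl ether, buffered with acetic acid so that the freed phenol stays protonated and neither the aryl pivalate nor the 4-hydroxybenzylic carbinol is disturbed.

**Step 6**
Reactants: 9 benzene-1,3,5-triol (phloroglucinol); 10 dodecanoyl chloride
Product: 11 1-(2,4,6-trihydroxyphenyl)dodecan-1-one
Conditions: AlCl3 (4 equiv), PhNO2, 65 °C; aq. HCl work-up
Reagents that add atoms: none
Why: Friedel–Crafts acylation of the symmetrical triol should stop at the monoketone because the first acyl group, hydrogen-bonded to both flanking hydroxyls, deactivates the ring.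

**Step 7**
Reactants: 8 4-[(1S,3S)-3-(2-fluoro-4-hydroxyphenyl)-1,3-dihydroxypropyl]phenyl pivalate; 11 1-(2,4,6-trihydroxyphenyl)dodecan-1-one
Product: 14 4-[(2S,4R)-4-(3-dodecanoyl-2,4,6-trihydroxyphenyl)-7-hydroxychroman-2-yl]phenyl pivalate (4'-O-pivaloylmyristinin A), via open-chain para-quinone methide 12 (not isolated), via cyclic para-quinone methide 13 (not isolated)
Conditions: (PhO)2P(O)OH (10 mol %), HFIP/CH2Cl2 (1:4), 5 mM, 0 °C to rt; then 11 (3 equiv), rt
Reagents that add atoms: none
Why: Proposed new method: the phosphoric acid should ionise only the C4 carbinol, which is para to the free C7 phenol, to quinone methide 12, where the C2 hydroxyl adds to the fluorine-bearing C8a and fluoride leaves as HF (addition–elimination) to give the alkoxy-stabilised cyclic quinone methide 13, which 11 then captures at C4 by 1,6-addition with rearomatisation of ring A. The closest known reactions are the displacement of fluoride ortho to an aryl ketone by a tethered oxygen nucleophile, the Brønsted-acid generation of para-quinone methides from 4-hydroxybenzyl alcohols and the acid-mediated Friedel–Crafts arylation of flavan-4-ols by phloroglucinols. Ring C closes in the 6-exo-trig mode on the C8=C8a bond, whereas attack of O1 on C4 would be a reversible 4-exo closure to a strained oxetane. C2 should keep its S configuration because the C2–O1 bond is never broken and the acyloxy-substituted ring B does not support a cation at C2, while the configuration of the second carbinol of 8 disappears in 12. The new C4 centre is set by pseudo-axial attack of 11 on the half-chair of 13 on the face opposite the C2 aryl group, as in known arylations of flavan-4-yl cations, which should give the 2,4-trans (2S,4R) product. The step needs ionisation at C4 and not at C2, and ring closure before 11 meets 12; the free phenol on ring A, the ester on ring B, the high dilution and the late addition of 11 are meant to secure this.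

**Step 8**
Reactants: 14 4-[(2S,4R)-4-(3-dodecanoyl-2,4,6-trihydroxyphenyl)-7-hydroxychroman-2-yl]phenyl pivalate
Product: 15 (+)-myristinin A
Conditions: NaOMe (4 equiv), MeOH (degassed), 0 °C; then AcOH
Reagents that add atoms: none
Why: Base-catalysed transesterification (methanolysis) of the aryl pivalate, run cold and briefly so that the ring B phenoxide does not open the C2–O1 bond, leaves both stereocentres untouched and should give the target.

**Compound list**
1 | 1-(2-fluoro-4-hydroxyphenyl)ethan-1-one | CC(=O)c1ccc(O)cc1F | starting material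
2 | 1-{4-[(tert-butyldimethylsilyl)oxy]-2-fluorophenyl}ethan-1-one | CC(=O)c1ccc(O[Si](C)(C)C(C)(C)C)cc1F | intermediate
3 | 4-hydroxybenzoic acid | OC(=O)c1ccc(O)cc1 | starting material
4 | 4-(pivaloyloxy)benzoic acid | CC(C)(C)C(=O)Oc1ccc(cc1)C(O)=O | intermediate
5 | 4-(pivaloyloxy)benzoyl chloride | CC(C)(C)C(=O)Oc1ccc(cc1)C(Cl)=O | intermediate
6 | 4-(3-{4-[(tert-butyldimethylsilyl)oxy]-2-fluorophenyl}-3-oxopropanoyl)phenyl pivalate | CC(C)(C)C(=O)Oc1ccc(cc1)C(=O)CC(=O)c1ccc(O[Si](C)(C)C(C)(C)C)cc1F | intermediate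
7 | 4-[(1S,3S)-3-{4-[(tert-butyldimethylsilyl)oxy]-2-fluorophenyl}-1,3-dihydroxypropyl]phenyl pivalate | CC(C)(C)C(=O)Oc1ccc(cc1)[C@@H](O)C[C@H](O)c1ccc(O[Si](C)(C)C(C)(C)C)cc1F | intermediate
8 | 4-[(1S,3S)-3-(2-fluoro-4-hydroxyphenyl)-1,3-dihydroxypropyl]phenyl pivalate | CC(C)(C)C(=O)Oc1ccc(cc1)[C@@H](O)C[C@H](O)c1ccc(O)cc1F | intermediate
9 | benzene-1,3,5-triol (phloroglucinol) | Oc1cc(O)cc(O)c1 | starting material
10 | dodecanoyl chloride | CCCCCCCCCCCC(Cl)=O | starting material
11 | 1-(2,4,6-trihydroxyphenyl)dodecan-1-one | CCCCCCCCCCCC(=O)c1c(O)cc(O)cc1O | intermediate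
12 | 4-[(1S,3Z)-3-(2-fluoro-4-oxocyclohexa-2,5-dien-1-ylidene)-1-hydroxypropyl]phenyl pivalate | CC(C)(C)C(=O)Oc1ccc(cc1)[C@@H](O)C/C=C2/C=CC(=O)C=C2F | intermediate
13 | 4-[(2S)-7-oxo-3,7-dihydro-2H-chromen-2-yl]phenyl pivalate | CC(C)(C)C(=O)Oc1ccc(cc1)[C@@H]1CC=C2C=CC(=O)C=C2O1 | intermediate
14 | 4-[(2S,4R)-4-(3-dodecanoyl-2,4,6-trihydroxyphenyl)-7-hydroxychroman-2-yl]phenyl pivalate | CCCCCCCCCCCC(=O)c1c(O)cc(O)c([C@@H]2C[C@@H](c3ccc(OC(=O)C(C)(C)C)cc3)Oc3cc(O)ccc32)c1O | intermediate
15 | (+)-myristinin A, 1-{2,4,6-trihydroxy-3-[(2S,4R)-7-hydroxy-2-(4-hydroxyphenyl)chroman-4-yl]phenyl}dodecan-1-one | CCCCCCCCCCCC(=O)c1c(O)cc(O)c([C@@H]2C[C@@H](c3ccc(O)cc3)Oc3cc(O)ccc32)c1O | target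

**Step count and risks**
Total step count: 8. Longest linear sequence: 6 steps (step 1 or 2, then steps 3, 4, 5, 7 and 8).

Steps most likely to fail:

Step 7. The open-chain quinone methide 12 may isomerise to the 4-hydroxystyrene, which can ionise at the allylic C2 carbinol and lose the S configuration. It may also oligomerise before O1 reaches C8a. The fallback makes the O1–C8a bond by a copper-catalysed Ullmann-type O-arylation in a bromo series and uses only known reaction types. It sets out from 4, used as its chloride 5. Purchased 1-(2-bromo-4-hydroxyphenyl)ethan-1-one is O-benzylated (BnBr, K2CO3, acetone) to 1-[4-(benzyloxy)-2-bromophenyl]ethan-1-one F1. Acylation of F1 with 5 under the conditions of step 3 should give 4-{3-[4-(benzyloxy)-2-bromophenyl]-3-oxopropanoyl}phenyl pivalate F2. Transfer hydrogenation as in step 4 should give 4-[(1S,3S)-3-[4-(benzyloxy)-2-bromophenyl]-1,3-dihydroxypropyl]phenyl pivalate F3. CuI (10 mol %), 3,4,7,8-tetramethyl-1,10-phenanthroline and Cs2CO3 in toluene at 110 °C should then close ring C through the hydroxyl next to ring B, since the other hydroxyl could only form a four-membered ring. This gives 4-[(2S,4S)-7-(benzyloxy)-4-hydroxychroman-2-yl]phenyl pivalate F4. Treatment of F4 with p-TsOH (20 mol %) and 11 (3 equiv) in dioxane at rt is a Friedel–Crafts arylation of the flavan-4-yl cation. It should give 4-[(2S,4R)-7-(benzyloxy)-4-(3-dodecanoyl-2,4,6-trihydroxyphenyl)chroman-2-yl]phenyl pivalate F5, with the nucleophile entering trans to the C2 aryl group. Hydrogenolysis (H2, Pd/C, EtOAc) removes the benzyl ether and comes back to the route at 14.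

Step 4. The strongly enolised, ortho-substituted diaryl diketone may be reduced incompletely or with poor catalyst control, stalling at the hydroxy ketone, which can dehydrate to a chalcone. The fallback sets C2 by a catalyst-controlled aldol addition instead and sets out from 2. 4-Hydroxybenzaldehyde is pivaloylated (PivCl, Et3N, CH2Cl2) to 4-formylphenyl pivalate F6. Ketone 2 is converted (Me3SiOTf, Et3N, CH2Cl2, 0 °C) into 1-{4-[(tert-butyldimethylsilyl)oxy]-2-fluorophenyl}-1-[(trimethylsilyl)oxy]ethene F7. A Mukaiyama aldol addition of F7 to F6 (SiCl4, chiral bisphosphoramide Lewis base, CH2Cl2, −78 °C, using the catalyst enantiomer that gives the S carbinol) should give 4-[(1S)-3-{4-[(tert-butyldimethylsilyl)oxy]-2-fluorophenyl}-1-hydroxy-3-oxopropyl]phenyl pivalate F8. An Evans–Saksena reduction (Me4NBH(OAc)3, MeCN/AcOH, −20 °C) delivers hydride from boron bound to the existing hydroxyl and should give the anti diol, coming back to the route at 7.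

Step 3. The magnesium enolate may be acylated on oxygen or twice on carbon, and the fluoro diketonate may cyclise to a flavone by displacement of fluoride by its enol oxygen. The fallback replaces the acylation by an aldol addition and oxidation and sets out from 2. Deprotonation of 2 with LiN(i-Pr)2 in THF at −78 °C and addition to the aldehyde F6 (made as above) should give racemic 4-(3-{4-[(tert-butyldimethylsilyl)oxy]-2-fluorophenyl}-1-hydroxy-3-oxopropyl)phenyl pivalate F9. Oxidation with Dess–Martin periodinane in CH2Cl2 under non-basic conditions comes back to the route at 6.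

**Further compounds**
F1 | step 7 | 1-[4-(benzyloxy)-2-bromophenyl]ethan-1-one | CC(=O)c1ccc(OCc2ccccc2)cc1Br
F2 | step 7 | 4-{3-[4-(benzyloxy)-2-bromophenyl]-3-oxopropanoyl}phenyl pivalate | CC(C)(C)C(=O)Oc1ccc(cc1)C(=O)CC(=O)c1ccc(OCc2ccccc2)cc1Br
F3 | step 7 | 4-[(1S,3S)-3-[4-(benzyloxy)-2-bromophenyl]-1,3-dihydroxypropyl]phenyl pivalate | CC(C)(C)C(=O)Oc1ccc(cc1)[C@@H](O)C[C@H](O)c1ccc(OCc2ccccc2)cc1Br
F4 | step 7 | 4-[(2S,4S)-7-(benzyloxy)-4-hydroxychroman-2-yl]phenyl pivalate | CC(C)(C)C(=O)Oc1ccc(cc1)[C@@H]1C[C@H](O)c2ccc(OCc3ccccc3)cc2O1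
F5 | step 7 | 4-[(2S,4R)-7-(benzyloxy)-4-(3-dodecanoyl-2,4,6-trihydroxyphenyl)chroman-2-yl]phenyl pivalate | CCCCCCCCCCCC(=O)c1c(O)cc(O)c([C@@H]2C[C@@H](c3ccc(OC(=O)C(C)(C)C)cc3)Oc3cc(OCc4ccccc4)ccc32)c1O
F6 | step 4 | 4-formylphenyl pivalate | CC(C)(C)C(=O)Oc1ccc(C=O)cc1
F7 | step 4 | 1-{4-[(tert-butyldimethylsilyl)oxy]-2-fluorophenyl}-1-[(trimethylsilyl)oxy]ethene | C=C(O[Si](C)(C)C)c1ccc(O[Si](C)(C)C(C)(C)C)cc1F
F8 | step 4 | 4-[(1S)-3-{4-[(tert-butyldimethylsilyl)oxy]-2-fluorophenyl}-1-hydroxy-3-oxopropyl]phenyl pivalate | CC(C)(C)C(=O)Oc1ccc(cc1)[C@@H](O)CC(=O)c1ccc(O[Si](C)(C)C(C)(C)C)cc1F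
F9 | step 3 | racemic 4-(3-{4-[(tert-butyldimethylsilyl)oxy]-2-fluorophenyl}-1-hydroxy-3-oxopropyl)phenyl pivalate | CC(C)(C)C(=O)Oc1ccc(cc1)C(O)CC(=O)c1ccc(O[Si](C)(C)C(C)(C)C)cc1F
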